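With the carbocycle (ring A) numbered C1–C14 (C1 = ring-fusion CH, C4 = quaternary C–O, C5 = CH–OAc, C13 = CH–OH) and the acrylate carbons as C15(=C17)–C16, the plan rests on opening the seven-membered α-methylene lactone (ring B: C1–C2–C3–C4–O–C16–C15) to a C1 ethynyl group, carbon monoxide and the tertiary C4 hydroxyl. One palladium-hydride carbonylation forges C15–C16 and C16–O, closing ring B and creating the exo-methylene ester only at the end. Its substrate is the ring A alkynol with C5 acetylated and C13 silylated, so that C4–OH alone can capture the acyl. It is built from geraniol, 1-(trimethylsilyl)propyne and ethyl tiglate via ring-closing metathesis.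

Key step: step 16

Remark: in step 11 the bisphosphine antipode must direct the alkynyl group to the Re face of C1; (S)-DTBM-SEGPHOS is written on that assumption, and its mirror image would be used if a model E-enone showed the opposite sense.

Macrocycle names below use the ring A numbering given above, not lowest IUPAC locants.

Step 1
Reactants: 1 geraniol
Product: 2 (2S,3S)-2,3-epoxygeraniol
Conditions: Ti(OiPr)4 (5 mol%), L-(+)-diethyl tartrate (6 mol%), t-BuOOH, 4 Å MS, CH2Cl2, −20 °C
Reagents that add atoms: tert-butyl hydroperoxide, CC(C)(C)OO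
Why: Sharpless asymmetric epoxidation: the Ti(OiPr)4–tartrate catalyst binds the allylic hydroxyl, so only the C4=C5 olefin reacts, and L-(+)-diethyl tartrate delivers oxygen to the face that gives the (2S,3S)-epoxide, which fixes C5 as S and C4 provisionally as S.

Step 2
Reactants: 2 (2S,3S)-2,3-epoxygeraniol
Product: 3 (2S,3R)-3,7-dimethyloct-6-ene-1,2,3-triol
Conditions: HClO4 (aq, cat.), THF/H2O, 0 °C → rt
Reagents that add atoms: water, O
Why: Acid-catalysed epoxide hydrolysis: water opens the protonated epoxide at the tertiary carbon C4 by backside attack (borderline SN2), inverting 4S to 4R while C5 keeps its oxygen and configuration, which gives the required (4R,5S) diol.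

Step 3
Reactants: 3 (2S,3R)-3,7-dimethyloct-6-ene-1,2,3-triol
Product: 5 (2R)-6-methyl-2-[(2S)-oxiran-2-yl]hept-5-en-2-ol, via primary tosylate 4 (not isolated)
Conditions: TsCl, Et3N, Bu2SnO (2 mol%), CH2Cl2, 0 °C → rt; then DBU, rt
Reagents that add atoms: none
Why: Bu2SnO-catalysed sulfonylation selects the primary C6 hydroxyl and the C5 hydroxyl then displaces the tosylate (intramolecular Williamson etherification) without touching either stereocentre, the amidine base being too weak to set off a Payne rearrangement.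

Step 4
Reactants: 5 (2R)-6-methyl-2-[(2S)-oxiran-2-yl]hept-5-en-2-ol; 6 1-(trimethylsilyl)propyne
Product: 8 (5S,6R)-6,10-dimethylundec-9-en-1-yne-5,6-diol, via alkynylsilane diol 7 (not isolated)
Conditions: 6, n-BuLi, TMEDA, THF, −78 → −20 °C; 5, −78 → 0 °C; then MeOH, rt; aq NH4Cl
Reagents that add atoms: none
Why: SN2 opening of the terminal epoxide at C6 by the propargylic organolithium (the known alkylation of lithiated 1-silylpropynes, one equivalent being spent on the tertiary hydroxyl) forms C6–C7 with C5 untouched, and the lithium methoxide formed on adding methanol cleaves the alkynyl silane.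

Step 5
Reactants: 8 (5S,6R)-6,10-dimethylundec-9-en-1-yne-5,6-diol
Product: 9 (4S,5R)-4-(but-3-yn-1-yl)-2,2,5-trimethyl-5-(4-methylpent-3-en-1-yl)-1,3-dioxolane
Conditions: Me2C(OMe)2, PPTS (cat.), CH2Cl2, rt
Reagents that add atoms: 2,2-dimethoxypropane, COC(C)(C)OC
Why: Acid-catalysed transketalisation ties the C4 and C5 hydroxyls into a dioxolane that withstands the organometallic steps ahead, with no change at either stereocentre.

Step 6
Reactants: 10 ethyl tiglate
Product: 11 ethyl (E)-4-bromo-2-methylbut-2-enoate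
Conditions: NBS, AIBN (cat.), PhCF3, 85 °C
Reagents that add atoms: N-bromosuccinimide, O=C1CCC(=O)N1Br
Why: Wohl–Ziegler radical bromination at the γ-methyl group of the enoate should give the allylic bromide with the E olefin retained, minor regioisomers being removed by distillation.

Step 7
Reactants: 9 (4S,5R)-4-(but-3-yn-1-yl)-2,2,5-trimethyl-5-(4-methylpent-3-en-1-yl)-1,3-dioxolane; 11 ethyl (E)-4-bromo-2-methylbut-2-enoate
Product: 13 ethyl (2E,5E)-2,6-dimethyl-8-[(4S,5R)-2,2,5-trimethyl-5-(4-methylpent-3-en-1-yl)-1,3-dioxolan-4-yl]octa-2,5-dienoate, via alkenylalane 12 (not isolated)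
Conditions: Me3Al, Cp2ZrCl2 (25 mol%), CH2Cl2, 0 °C → rt; then 11, Pd(PPh3)4 (5 mol%), THF, 0 °C → rt
Reagents that add atoms: trimethylaluminium, C[Al](C)C
Why: Negishi Cp2ZrCl2-catalysed methylalumination adds methyl to C8 and aluminium to C9 in a syn sense (E olefin), and palladium-catalysed cross-coupling of the alkenylalane at the CH2 terminus of the allylic bromide then forms C9–C10 with both olefin geometries retained.

Step 8
Reactants: 13 ethyl (2E,5E)-2,6-dimethyl-8-[(4S,5R)-2,2,5-trimethyl-5-(4-methylpent-3-en-1-yl)-1,3-dioxolan-4-yl]octa-2,5-dienoate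
Product: 14 (2E,5E)-N-methoxy-N,2,6-trimethyl-8-[(4S,5R)-2,2,5-trimethyl-5-(4-methylpent-3-en-1-yl)-1,3-dioxolan-4-yl]octa-2,5-dienamide
Conditions: MeNH(OMe)·HCl, i-PrMgCl, THF, −20 °C
Reagents that add atoms: N,O-dimethylhydroxylamine hydrochloride, CNOC.Cl
Why: Weinreb amide formation by aminolysis of the ester with the magnesium amide of N,O-dimethylhydroxylamine proceeds at low temperature, where the weakly basic amide should not deconjugate the enoate.

Step 9
Reactants: 14 (2E,5E)-N-methoxy-N,2,6-trimethyl-8-[(4S,5R)-2,2,5-trimethyl-5-(4-methylpent-3-en-1-yl)-1,3-dioxolan-4-yl]octa-2,5-dienamide; 15 vinylmagnesium bromide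
Product: 16 (4E,7E)-4,8-dimethyl-10-[(4S,5R)-2,2,5-trimethyl-5-(4-methylpent-3-en-1-yl)-1,3-dioxolan-4-yl]deca-1,4,7-trien-3-one
Conditions: 15, THF, −78 → 0 °C; poured into cold 1 M HCl
Reagents that add atoms: none
Why: Weinreb ketone synthesis: the chelated tetrahedral adduct survives until the cold acidic quench, so only one vinyl group is added and the liberated amine is protonated before it can add to the vinyl ketone.

Step 10
Reactants: 16 (4E,7E)-4,8-dimethyl-10-[(4S,5R)-2,2,5-trimethyl-5-(4-methylpent-3-en-1-yl)-1,3-dioxolan-4-yl]deca-1,4,7-trien-3-one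
Product: 17 (4R,5S,1(14)E,8E,11E)-4,5-(isopropylidenedioxy)-4,8,12-trimethylcyclotetradeca-1(14),8,11-trien-13-one
Conditions: second-generation Grubbs catalyst (10 mol%), 1,4-benzoquinone (10 mol%), toluene (1 mM), 80 °C
Reagents that add atoms: none
Why: Ring-closing metathesis between the vinyl ketone and the isopropylidene terminus (loss of 2-methylpropene) forms C14=C1 and ring A at high dilution, since the E geometry of C11=C12 rules out six-membered closure onto C8=C9 and the internal trisubstituted olefins are too hindered to compete.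

Step 11
Reactants: 17 (4R,5S,1(14)E,8E,11E)-4,5-(isopropylidenedioxy)-4,8,12-trimethylcyclotetradeca-1(14),8,11-trien-13-one; 18 (triisopropylsilyl)acetylene
Product: 19 (1R,4R,5S,8E,11E)-4,5-(isopropylidenedioxy)-4,8,12-trimethyl-1-[(triisopropylsilyl)ethynyl]cyclotetradeca-8,11-dien-13-one
Conditions: 18, [Rh(OAc)(C2H4)2]2 (2.5 mol%), (S)-DTBM-SEGPHOS (6 mol%), 1,4-dioxane, 80 °C
Reagents that add atoms: none
Why: Rhodium-catalysed asymmetric conjugate alkynylation of a β-monosubstituted E-enone: the alkynylrhodium species inserts only the α-unsubstituted C14=C1 enone, the chiral bisphosphine directs the alkynyl group to the Re face of C1 (1R), and the bulky silyl group suppresses alkyne dimerisation.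

Step 12
Reactants: 19 (1R,4R,5S,8E,11E)-4,5-(isopropylidenedioxy)-4,8,12-trimethyl-1-[(triisopropylsilyl)ethynyl]cyclotetradeca-8,11-dien-13-one
Product: 22 (1R,4R,5S,8E,11E)-1-ethynyl-4,5-dihydroxy-4,8,12-trimethylcyclotetradeca-8,11-dien-13-one, via silver acetylide 20 (not isolated), via terminal alkyne acetonide 21 (not isolated)
Conditions: AgF, MeOH, rt, dark; then 1 M HCl, rt
Reagents that add atoms: none
Why: AgF-mediated protodesilylation converts the alkynylsilane into the silver acetylide, which hydrochloric acid protonates, and continued exposure to the methanolic acid hydrolyses the ketal, neither operation affecting a stereocentre or the enone.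

Step 13
Reactants: 22 (1R,4R,5S,8E,11E)-1-ethynyl-4,5-dihydroxy-4,8,12-trimethylcyclotetradeca-8,11-dien-13-one
Product: 23 (1R,4R,5S,8E,11E)-5-acetoxy-1-ethynyl-4-hydroxy-4,8,12-trimethylcyclotetradeca-8,11-dien-13-one
Conditions: Ac2O, pyridine, CH2Cl2, 0 °C → rt
Reagents that add atoms: acetic anhydride, CC(=O)OC(C)=O
Why: Acylation with acetic anhydride and pyridine takes place only at the secondary C5 hydroxyl, the tertiary C4 hydroxyl being too hindered.

Step 14
Reactants: 23 (1R,4R,5S,8E,11E)-5-acetoxy-1-ethynyl-4-hydroxy-4,8,12-trimethylcyclotetradeca-8,11-dien-13-one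
Product: 24 (1R,4R,5S,8E,11E,13R)-5-acetoxy-1-ethynyl-4,8,12-trimethylcyclotetradeca-8,11-diene-4,13-diol
Conditions: (S)-2-methyl-CBS-oxazaborolidine [(S)-1-methyl-3,3-diphenyltetrahydro-1H,3H-pyrrolo[1,2-c][1,3,2]oxazaborole], catecholborane, toluene, −78 °C
Reagents that add atoms: none
Why: Corey–Bakshi–Shibata reduction: the (S)-oxazaborolidine binds the ketone with the C12 alkenyl group as the large and C14H2 as the small substituent and delivers hydride in a 1,2 sense to give the 13R allylic alcohol, while catecholborane at −78 °C leaves the alkyne and the acetate alone.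

Step 15
Reactants: 24 (1R,4R,5S,8E,11E,13R)-5-acetoxy-1-ethynyl-4,8,12-trimethylcyclotetradeca-8,11-diene-4,13-diol
Product: 25 (1R,4R,5S,8E,11E,13R)-5-acetoxy-13-(tert-butyldimethylsilyloxy)-1-ethynyl-4,8,12-trimethylcyclotetradeca-8,11-dien-4-ol
Conditions: TBSCl, imidazole, DMF, rt
Reagents that add atoms: tert-butyldimethylsilyl chloride, CC(C)(C)[Si](C)(C)Cl
Why: Silylation with TBSCl and imidazole is confined to the secondary allylic C13 hydroxyl, because the tertiary C4 hydroxyl does not react under these conditions.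

Step 16
Reactants: 25 (1R,4R,5S,8E,11E,13R)-5-acetoxy-13-(tert-butyldimethylsilyloxy)-1-ethynyl-4,8,12-trimethylcyclotetradeca-8,11-dien-4-ol
Product: 26 13-O-TBS derivative of the target
Conditions: Pd2(dba)3·CHCl3 (4 mol%), dppb (10 mol%), CO (40 bar), H2 (14 bar), CH2Cl2, 95 °C (autoclave)
Reagents that add atoms: carbon monoxide, [C-]#[O+]
Why: Proposed new method: a palladium hydride formed from zerovalent palladium, dppb and H2 adds in the Markovnikov sense to the terminal alkyne (Pd on C15, H on C17), CO inserts to give the C15–C16 acylpalladium, and the C4 hydroxyl attacks C16 to release the lactone and regenerate the hydride. The closest known reaction type is the palladium-catalysed cyclocarbonylation of but-3-yn-1-ols and pent-4-yn-1-ols to five- and six-membered α-methylene lactones, and closure of a seven-membered ring onto a tertiary alcohol is the unproven extension. Ring B (C1–C2–C3–C4–O–C16–C15) closes by 7-exo-trig acyl substitution of the C4 oxygen at the acylpalladium carbon, the C15–C16 bond being made just before by migratory insertion. No stereocentre is formed, and C1 and C4 are already fixed in 25. The step needs branched rather than linear acylation, which Markovnikov hydropalladation under the chelating bisphosphine favours and which the substrate enforces because only the branched acyl can reach the C4 oxygen through a seven-membered ring. It also needs C4–OH to be the only competent nucleophile, which the C13 silyl ether (blocking six-membered lactonisation) and the C5 acetate secure, while the trisubstituted ring olefins are too hindered to insert into the hydride.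

Step 17
Reactants: 26 13-O-TBS derivative of the target
Product: 27 target
Conditions: HF·pyridine, pyridine, THF, 0 °C → rt
Reagents that add atoms: none
Why: Fluoride-mediated desilylation with the mildly acidic HF·pyridine complex cleaves the silyl ether without forming a C13 alkoxide, which avoids translactonisation to the six-membered lactone, acetate migration and conjugate addition to the acrylate.

Compound list
1 | geraniol, (2E)-3,7-dimethylocta-2,6-dien-1-ol | CC(C)=CCC/C(C)=C/CO | starting material
2 | (2S,3S)-2,3-epoxygeraniol, [(2S,3S)-3-methyl-3-(4-methylpent-3-en-1-yl)oxiran-2-yl]methanol | OC[C@@H]1O[C@@]1(C)CCC=C(C)C | intermediate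
3 | (2S,3R)-3,7-dimethyloct-6-ene-1,2,3-triol | OC[C@H](O)[C@](C)(O)CCC=C(C)C | intermediate
4 | (2S,3R)-2,3-dihydroxy-3,7-dimethyloct-6-en-1-yl 4-methylbenzenesulfonate | Cc1ccc(cc1)S(=O)(=O)OC[C@H](O)[C@](C)(O)CCC=C(C)C | intermediate (not isolated)
5 | (2R)-6-methyl-2-[(2S)-oxiran-2-yl]hept-5-en-2-ol | CC(C)=CCC[C@@](C)(O)[C@@H]1CO1 | intermediate
6 | 1-(trimethylsilyl)propyne | CC#C[Si](C)(C)C | starting material
7 | (5S,6R)-6,10-dimethyl-1-(trimethylsilyl)undec-9-en-1-yne-5,6-diol | C[Si](C)(C)C#CCC[C@H](O)[C@](C)(O)CCC=C(C)C | intermediate (not isolated)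
8 | (5S,6R)-6,10-dimethylundec-9-en-1-yne-5,6-diol | C#CCC[C@H](O)[C@](C)(O)CCC=C(C)C | intermediate
9 | (4S,5R)-4-(but-3-yn-1-yl)-2,2,5-trimethyl-5-(4-methylpent-3-en-1-yl)-1,3-dioxolane | C#CCC[C@@H]1OC(C)(C)O[C@]1(C)CCC=C(C)C | intermediate
10 | ethyl tiglate, ethyl (E)-2-methylbut-2-enoate | C/C=C(\C)C(=O)OCC | starting material
11 | ethyl (E)-4-bromo-2-methylbut-2-enoate | BrC/C=C(\C)C(=O)OCC | intermediate
12 | dimethyl{(E)-2-methyl-4-[(4S,5R)-2,2,5-trimethyl-5-(4-methylpent-3-en-1-yl)-1,3-dioxolan-4-yl]but-1-en-1-yl}aluminium | C[Al](C)/C=C(\C)CC[C@@H]1OC(C)(C)O[C@]1(C)CCC=C(C)C | intermediate (not isolated)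
13 | ethyl (2E,5E)-2,6-dimethyl-8-[(4S,5R)-2,2,5-trimethyl-5-(4-methylpent-3-en-1-yl)-1,3-dioxolan-4-yl]octa-2,5-dienoate | CCOC(=O)/C(C)=C/C/C=C(\C)CC[C@@H]1OC(C)(C)O[C@]1(C)CCC=C(C)C | intermediate
14 | (2E,5E)-N-methoxy-N,2,6-trimethyl-8-[(4S,5R)-2,2,5-trimethyl-5-(4-methylpent-3-en-1-yl)-1,3-dioxolan-4-yl]octa-2,5-dienamide | CON(C)C(=O)/C(C)=C/C/C=C(\C)CC[C@@H]1OC(C)(C)O[C@]1(C)CCC=C(C)C | intermediate
15 | vinylmagnesium bromide | C=C[Mg]Br | starting material
16 | (4E,7E)-4,8-dimethyl-10-[(4S,5R)-2,2,5-trimethyl-5-(4-methylpent-3-en-1-yl)-1,3-dioxolan-4-yl]deca-1,4,7-trien-3-one | C=CC(=O)/C(C)=C/C/C=C(\C)CC[C@@H]1OC(C)(C)O[C@]1(C)CCC=C(C)C | intermediate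
17 | (4R,5S,1(14)E,8E,11E)-4,5-(isopropylidenedioxy)-4,8,12-trimethylcyclotetradeca-1(14),8,11-trien-13-one (ring A dienone, C13 ketone) | O=C1/C=C/CC[C@@]2(C)OC(C)(C)O[C@H]2CC/C(C)=C/C/C=C1\C | intermediate
18 | (triisopropylsilyl)acetylene | C#C[Si](C(C)C)(C(C)C)C(C)C | starting material
19 | (1R,4R,5S,8E,11E)-4,5-(isopropylidenedioxy)-4,8,12-trimethyl-1-[(triisopropylsilyl)ethynyl]cyclotetradeca-8,11-dien-13-one | CC(C)[Si](C(C)C)(C(C)C)C#C[C@@H]1CC[C@@]2(C)OC(C)(C)O[C@H]2CC/C(C)=C/C/C=C(\C)C(=O)C1 | intermediate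
20 | silver acetylide of 21 (silver on the terminal alkyne carbon C17) | [Ag]C#C[C@@H]1CC[C@@]2(C)OC(C)(C)O[C@H]2CC/C(C)=C/C/C=C(\C)C(=O)C1 | intermediate (not isolated)
21 | (1R,4R,5S,8E,11E)-1-ethynyl-4,5-(isopropylidenedioxy)-4,8,12-trimethylcyclotetradeca-8,11-dien-13-one | C#C[C@@H]1CC[C@@]2(C)OC(C)(C)O[C@H]2CC/C(C)=C/C/C=C(\C)C(=O)C1 | intermediate (not isolated)
22 | (1R,4R,5S,8E,11E)-1-ethynyl-4,5-dihydroxy-4,8,12-trimethylcyclotetradeca-8,11-dien-13-one | C#C[C@@H]1CC[C@@](C)(O)[C@@H](O)CC/C(C)=C/C/C=C(\C)C(=O)C1 | intermediate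
23 | (1R,4R,5S,8E,11E)-5-acetoxy-1-ethynyl-4-hydroxy-4,8,12-trimethylcyclotetradeca-8,11-dien-13-one | C#C[C@@H]1CC[C@@](C)(O)[C@@H](OC(C)=O)CC/C(C)=C/C/C=C(\C)C(=O)C1 | intermediate
24 | (1R,4R,5S,8E,11E,13R)-5-acetoxy-1-ethynyl-4,8,12-trimethylcyclotetradeca-8,11-diene-4,13-diol | C#C[C@@H]1CC[C@@](C)(O)[C@@H](OC(C)=O)CC/C(C)=C/C/C=C(C)/[C@H](O)C1 | intermediate
25 | (1R,4R,5S,8E,11E,13R)-5-acetoxy-13-(tert-butyldimethylsilyloxy)-1-ethynyl-4,8,12-trimethylcyclotetradeca-8,11-dien-4-ol (key-step precursor) | C#C[C@@H]1CC[C@@](C)(O)[C@@H](OC(C)=O)CC/C(C)=C/C/C=C(C)/[C@H](O[Si](C)(C)C(C)(C)C)C1 | intermediate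
26 | 13-O-TBS derivative of the target (rings A and B, C4–O–C16 lactone, 5-OAc, 13-OTBS) | C=C1C(=O)O[C@]2(C)CC[C@@H]1C[C@@H](O[Si](C)(C)C(C)(C)C)/C(C)=C/C/C=C(\C)CC[C@@H]2OC(C)=O | intermediate
27 | target | C=C1C(=O)O[C@]2(C)CC[C@@H]1C[C@@H](O)/C(C)=C/C/C=C(\C)CC[C@@H]2OC(C)=O | target

Total step count: 17.
Longest linear sequence: 16 steps (geraniol 1 to 27 through steps 1–5 and 7–17); step 6 is a one-step side branch.

Steps most likely to fail

1. Step 16 (Proposed new method). Capture of the acylpalladium by the hindered tertiary hydroxyl in a seven-membered closure may be slower than hydrogenolysis of the acyl, reduction or oligomerisation of the alkyne, or hydride-induced migration of the skipped diene. The fallback uses known chemistry, sets out from 25 and removes the hydride from the picture. Stannylcupration of the terminal alkyne (Me3SnCu·SMe2, THF/MeOH, −63 °C) places tin on the internal carbon and gives the 2-(trimethylstannyl)alkene F1. Iododestannylation (I2, CH2Cl2, 0 °C) gives the 2-iodoalkene F2. Palladium-catalysed intramolecular alkoxycarbonylation of the vinyl iodide (Pd(PPh3)4, CO 3 bar, Et3N, MeCN, 60 °C), the classical vinyl halide route to α-methylene lactones, fixes the acyl on C15 by oxidative addition and comes back to the route at 26.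

2. Step 11. The conformational bias of the macrocycle may override the catalyst (poor facial selectivity at C1), or alkyne dimerisation on rhodium may outrun insertion of the enone. The fallback sets out from 17 and replaces catalyst control by a stoichiometric aluminium acetylide under substrate control. Nickel-catalysed conjugate addition of dimethylaluminium (trimethylsilyl)acetylide (from ethynyltrimethylsilane, n-BuLi and Me2AlCl; Ni(acac)2 and diisobutylaluminium hydride i-Bu2AlH as catalyst precursor, Et2O, −5 °C) should give the trimethylsilylalkynyl ketone F3 by peripheral attack on the ring, the C1 epimers being separated by chromatography. AgNO3-catalysed protodesilylation in aqueous acetone then gives 21, and methanolic HCl as in step 12 comes back to the route at 22.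

3. Step 10. Both metathesis partners initiate poorly (electron-poor vinyl ketone, trisubstituted isopropylidene), so slow turnover at high dilution may lead to oligomerisation or loss of the vinyl ketone. The fallback sets out from 14 and closes the ring at the alcohol oxidation level. Diisobutylaluminium hydride i-Bu2AlH (THF, −78 °C) reduces the Weinreb amide to the enal F4. Addition of 15 gives the divinyl carbinol F5 (both C13 epimers, of no consequence). Ring-closing metathesis of this electron-rich allylic alcohol (second-generation Grubbs catalyst, toluene, 80 °C, high dilution) should initiate readily at the vinyl carbinol and give the macrocyclic dienol F6. MnO2 (CH2Cl2, rt) oxidises the doubly allylic alcohol and comes back to the route at 17.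

Further compounds
F1 | step 16 | (1R,4R,5S,8E,11E,13R)-5-acetoxy-13-(tert-butyldimethylsilyloxy)-4,8,12-trimethyl-1-[1-(trimethylstannyl)ethenyl]cyclotetradeca-8,11-dien-4-ol | C=C([Sn](C)(C)C)[C@@H]1CC[C@@](C)(O)[C@@H](OC(C)=O)CC/C(C)=C/C/C=C(C)/[C@H](O[Si](C)(C)C(C)(C)C)C1
F2 | step 16 | (1R,4R,5S,8E,11E,13R)-5-acetoxy-13-(tert-butyldimethylsilyloxy)-1-(1-iodoethenyl)-4,8,12-trimethylcyclotetradeca-8,11-dien-4-ol | C=C(I)[C@@H]1CC[C@@](C)(O)[C@@H](OC(C)=O)CC/C(C)=C/C/C=C(C)/[C@H](O[Si](C)(C)C(C)(C)C)C1
F3 | step 11 | (1R,4R,5S,8E,11E)-4,5-(isopropylidenedioxy)-4,8,12-trimethyl-1-[(trimethylsilyl)ethynyl]cyclotetradeca-8,11-dien-13-one | C[Si](C)(C)C#C[C@@H]1CC[C@@]2(C)OC(C)(C)O[C@H]2CC/C(C)=C/C/C=C(\C)C(=O)C1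
F4 | step 10 | (2E,5E)-2,6-dimethyl-8-[(4S,5R)-2,2,5-trimethyl-5-(4-methylpent-3-en-1-yl)-1,3-dioxolan-4-yl]octa-2,5-dienal | O=C/C(C)=C/C/C=C(\C)CC[C@@H]1OC(C)(C)O[C@]1(C)CCC=C(C)C
F5 | step 10 | (4E,7E)-4,8-dimethyl-10-[(4S,5R)-2,2,5-trimethyl-5-(4-methylpent-3-en-1-yl)-1,3-dioxolan-4-yl]deca-1,4,7-trien-3-ol (both C3 epimers) | C=CC(O)/C(C)=C/C/C=C(\C)CC[C@@H]1OC(C)(C)O[C@]1(C)CCC=C(C)C
F6 | step 10 | (4R,5S,1(14)E,8E,11E)-4,5-(isopropylidenedioxy)-4,8,12-trimethylcyclotetradeca-1(14),8,11-trien-13-ol (both C13 epimers) | OC1/C=C/CC[C@@]2(C)OC(C)(C)O[C@H]2CC/C(C)=C/C/C=C1\C
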